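The pitfall in a kinetic resolution is to carry the excess of an early reading over to the end of the flask. Here are the flasks, the earlier run and the conventions.

all flasks: free catalyst 0.12 mM

| run | left-handed substrate | right-handed substrate | reagent | temperature | remark | time |
|---|---|---|---|---|---|---|
| Wednesday's | 0.30 M | 0.30 M | 0.60 M (fed, over 6.0 d) | 25 °C | run made earlier; the fed solution adds 0.20 times the starting volume |  |
| oak | 0.20 M | 0.20 M | 0.600 M (fed, over 6.0 d) | 25 °C | the fed solution adds 0.20 times the starting volume | 25 d |
| alder | 0.20 M | 0.20 M | 0.600 M (fed, over 6.0 d) | 40 °C | the fed solution adds 0.20 times the starting volume | 25 d |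
| ash | 0.20 M | 0.20 M | 0.600 M (fed, over 6.0 d) | 10 °C | the fed solution adds 0.20 times the starting volume | 25 d |

Wednesday's run (percent of the left-handed substrate and right-handed substrate together charged)

| time / d | left-handed product / % | right-handed product / % | left-handed substrate / % |
|---|---|---|---|
| 0.208 | 0 | 1.8 | 49.7 |
| 0.417 | 2.6 | 0.4 | 50.5 |
| 0.625 | 0.9 | 0 | 49.9 |
| 1.25 | 0.4 | 0 | 47.2 |
| 2.50 | 10.4 | 1.7 | 39.9 |

(standard deviation of a reading: 1 percentage point)

- free catalyst is single-handed; left-handed substrate and right-handed substrate are mirror images of each other, charged as a racemate, each of them at the stated concentration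
- every charge counts on the volume at the start, and the solution that is fed holds the whole dose
- the numbers in the tables scatter with a standard deviation of 1 percentage point
- on the list of suspects stand: free catalyst + left-handed substrate <-> catalyst intermediate A; free catalyst + right-handed substrate <-> catalyst intermediate B; reagent + catalyst intermediate A -> free catalyst + left-handed product; reagent + catalyst intermediate B -> free catalyst + right-handed product; 2 reagent -> homo dimer; reagent <-> dormant form; 2 free catalyst -> spent catalyst
- the earlier runs do not show what temperature does; that part of a forecast is a guess
- an excess is below zero if the other one leads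

1. which flask leads in excess of left-handed product over right-handed product ("all alike" within 1.5 percentage points) (oak / alder / ash / all alike)
2. excess of left-handed product over right-handed product at the end, oak
3. excess of left-handed product over right-handed product at the end, alder
4. excess of left-handed product over right-handed product at the end, ash

In Wednesday's run at 2.50 d, the left-handed product reads 10.4% and the right-handed product 1.7%, so you read an excess of

71.9%

and a selectivity factor near 6.12. With a scatter of 1 percentage point on so small a peak, that ratio is loose. The first estimate says this excess stands in oak at the end. The objection is that the list of suspects lets the reagent go on to the right-handed substrate through catalyst intermediate B, so count what the reagent can do beyond the left-handed substrate: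

[reagent] charged − [left-handed substrate] charged = 0.400 M

This is the reagent surplus, reckoned per starting volume. In oak it is twice the 0.20 M of right-handed substrate, so the second estimate lets the excess fall to zero.

That has an objection too, since the surplus has other exits. Wednesday's loss of left-handed substrate grows from 2.8 points at 1.25 d to 10 points at 2.50 d, a factor of

3.61 against a squared time ratio of 4.00

Within the scatter of 1 point, Wednesday's readings fit a rate first order in [reagent] while the feed builds it up. By 2.50 d Wednesday's feed has delivered 0.250 M per starting volume, and the two products account for 0.0726 M. The remaining 0.177 M is not read, so it may be free reagent, homo dimer or dormant form. The share of the surplus that reaches the right-handed substrate cannot be read from this run. The reckoning here therefore commits to a bracket for oak, between zero and 71.9%, and the earlier runs give no temperature effect.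

The forecast commits to points: 35% for oak, 17% for alder, 58% for ash, with ash leading. It marks its temperature ground as a guess: “Warmer means faster and less selective, so lower ee.”

The flasks give 49.8% for oak, 69.0% for alder and 51.0% for ash, so alder leads, the flask the forecast put lowest.

    free catalyst + left-handed substrate ⇌ catalyst intermediate A (K = 120 M⁻¹, k = 100 M⁻¹ min⁻¹, Ea = 58.0 kJ mol⁻¹, ΔH = 2.00 kJ mol⁻¹)
    free catalyst + right-handed substrate ⇌ catalyst intermediate B (K = 2.60 M⁻¹, k = 49.0 M⁻¹ min⁻¹, Ea = 50.0 kJ mol⁻¹, ΔH = −53.0 kJ mol⁻¹)
    reagent + catalyst intermediate A → free catalyst + left-handed product (k = 6.80 M⁻¹ min⁻¹, Ea = 58.0 kJ mol⁻¹)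
    reagent + catalyst intermediate B → free catalyst + right-handed product (k = 2.60 M⁻¹ min⁻¹, Ea = 57.0 kJ mol⁻¹)
    2 reagent → homo dimer (k = 0.00130 M⁻¹ min⁻¹, Ea = 70.0 kJ mol⁻¹)
    reagent ⇌ dormant form (K = 0.240, k = 0.00200 min⁻¹, Ea = 104 kJ mol⁻¹, ΔH = −64.0 kJ mol⁻¹)
    2 free catalyst → spent catalyst (k = 5.50 M⁻¹ min⁻¹, Ea = 54.0 kJ mol⁻¹)
    (constants at 40 °C)

Of alder's surplus of 0.400 M, the homo dimer holds 0.342 M of reagent per starting volume at 25.0 d and the right-handed product 0.0366 M, a ratio of 9.34, while oak's 0.225 M against 0.0671 M gives 3.36. The neighbour of alder charged with 0.24 M of reagent has a surplus of 0.0400 M, and it ends with right-handed product at 2.10% of the two substrates charged together and an excess of 91.9%.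

The readings come from a simulation from invented constants, noise included.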